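The invariant I tried between the two earlier runs was the molar amount of target, not its percentage: at 80.0 s the midnight reading came to 0.0276 M and the autumn reading to 0.0270 M, although autumn was charged with 2.25 times the solid substrate. Those two figures are good to 0.00240 M and 0.00540 M, so their match is a match of scattered readings and shows no constant amount.

| setting | midnight | autumn | flask |
|---|---|---|---|
| solid substrate | 0.12 M | 0.27 M | 0.18 M |
| solid reagent | 0.171 M | 0.171 M | 0.171 M |
| remark | run made earlier | run made earlier |  |
| time |  |  | 2.0 min |

| run | time / s | target / % |
|---|---|---|
| midnight | 10.0 | 3 |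
| midnight | 25.0 | 1 |
| midnight | 50.0 | 10 |
| midnight | 80.0 | 23 |
| autumn | 20.0 | 2 |
| autumn | 40.0 | 5 |
| autumn | 50.0 | 5 |
| autumn | 80.0 | 10 |

(readings scatter by 2 percentage points)

- at the start none of the solid reagent is in solution
- at the start none of the solid substrate is in solution
- a reading or a percentage of target counts all its forms, free or not

- amount of target in percent of the solid substrate charged, at 6.0 s, 30 s and 2.0 min

So, as a working assumption, I reckoned the flask in molar terms: the level at 80.0 s, carried forward by a rise per minute, then divided by the flask's charge. In this reckoning that charge is a plain divisor. The solid reagent stands at 0.171 M in all three flasks, so these runs cannot show its effect. Readings before 50.0 s do not enter my reckoning. The later ones do: an autumn reading at 80.0 s off by 2 percentage points moves my 2.0 min figure by 3.5 points, the same slip at midnight by 1.6 points.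

Averaged over both runs, the level at 80.0 s was 0.0273 M, and the rise from 50.0 s was 0.0291 M min⁻¹, which I call the molar pace. Carried forward, it gave me 25.9% at 2.0 min; back at 30 s it gave 1.69%, and at 6.0 s the line is useless, as the readings show an induction period. The forecast reasoned “So the target formed does not depend on the substrate charged” and gave 0.3%, 2.7% and 30%, higher than mine at 2.0 min.

The flask gave 0.0559%, 3.40% and 21.6% at those times. At 0.964 min dissolved target was being made 2.30 times faster than it was used up.

    solid reagent ⇌ partner, rate k1*(cs1 - [partner]) while solid is left; crystals form when [partner] > cs1 (solubility = 0.110 M, k = 0.00720 s⁻¹)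
    solid substrate ⇌ dissolved substrate, rate k2*(cs2 - [dissolved substrate]) while solid is left; crystals form when [dissolved substrate] > cs2 (solubility = 0.0950 M, k = 0.00930 s⁻¹)
    solid substrate + target → side product (k = 0.130 M⁻¹ s⁻¹)
    dissolved substrate + partner → target (k = 2.20 M⁻¹ s⁻¹)
    solid product ⇌ target, rate k5*(cs5 - [target]) while solid is left; crystals form when [target] > cs5 (solubility = 0.0760 M, k = 0.400 s⁻¹)

Counted from the level of 0.0273 M, the flask's 0.0389 M at 2.0 min is a rise of 0.0174 M min⁻¹, slower than the molar pace of 0.0291 M min⁻¹. A flask with twice the solid reagent reached 21.6%, a rise of 0.0173 M min⁻¹.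

Readings and results are simulated for an exercise; the scatter is artificial.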